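## Retrosynthetic overview

1. Target 19 is disconnected at the C6 ester to (−)-loliolide 17 and palmitoyl chloride. 17 comes from ketolactone 16 by equatorial hydride delivery at C6, and 16 from the (6R)-carbinol 15 and its benzoate 14.
2. The strategy rests on the butenolide ring O1–C2(=O)–C3=C3a–C7a. Without O1 it is a cyclobutenone fused to the cyclohexane, whose C2–C3 and C7a–C3a bonds are the two bonds of a ketene-equivalent plus alkyne [2+2], with the methyl-bearing quaternary C7a as the ketene α-carbon. Baeyer–Villiger oxidation puts O1 back (13 to 14).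
3. Cyclobutenone 13 is opened to the acyclic α-methyl amide 10 carrying a terminal alkyne. The cyclohexane and cyclobutene rings form together in step 7; the butenolide follows by oxygen insertion in step 8.
4. C7a is set in step 7 by an equatorial C6 benzoyloxy group in the chair-like tether, so an achiral amide suffices and any C7a epimer is a separable diastereomer. An ester is used at C6 because a ketal oxygen γ to the amide carbon would add to the keteniminium carbon and would have to sit syn-axial to two methyl groups. C6 is inverted afterwards through the ketone.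
5. Amide 10 comes from the lithium enolate of 1-propanoylpyrrolidine 7 and the (R)-epoxide 4, made by hydrolytic kinetic resolution, epoxidation and Ohira–Bestmann alkynylation from 2,2-dimethylpent-4-enal 1.

Key step: step 7

Numbering remark: the labels O1, C2, C3, C3a, C4–C7, C7a of the benzofuranone core of the target are used for the corresponding atoms of all intermediates.

Assumption: the hydrolytic kinetic resolution is taken to follow its usual sense for alkyl-substituted terminal epoxides, the (R,R)-(salen)Co catalyst leaving the (R)-epoxide; if the recovered epoxide proves to be (S), the (S,S)-catalyst is used and nothing else changes.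

## Route

Step 1
Reactants: 1 2,2-dimethylpent-4-enal
Product: 2 4,4-dimethylhex-1-en-5-yne
Conditions: Ohira–Bestmann reagent, K2CO3, MeOH, 0→25 °C; pentane extraction, careful distillation (volatile)
Reagents that add atoms: dimethyl (1-diazo-2-oxopropyl)phosphonate (Ohira–Bestmann reagent), CC(=O)C(=[N+]=[N-])P(=O)(OC)OC
Why: Seyferth–Gilbert homologation in its Ohira–Bestmann form should convert the non-enolisable α-quaternary aldehyde into the terminal alkyne (olefination to a diazoalkene, then 1,2-hydrogen shift of the alkylidene carbene) under carbonate conditions that leave the alkene untouched.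

Step 2
Reactants: 2 4,4-dimethylhex-1-en-5-yne
Product: 3 rac-2-(2,2-dimethylbut-3-yn-1-yl)oxirane
Conditions: mCPBA, NaHCO3, CH2Cl2, 0→25 °C
Reagents that add atoms: mCPBA (3-chloroperoxybenzoic acid), OOC(=O)c1cccc(Cl)c1
Why: Prilezhaev epoxidation, in which the peracid oxidises the alkene much faster than the terminal alkyne; the new stereocentre forms racemic and is resolved in step 3.

Step 3
Reactants: 3 rac-2-(2,2-dimethylbut-3-yn-1-yl)oxirane
Product: 4 (2R)-2-(2,2-dimethylbut-3-yn-1-yl)oxirane
Conditions: (R,R)-(salen)Co(III)OAc (0.5 mol %), H2O (0.55 equiv), THF, 0→25 °C; distillation from the diol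
Reagents that add atoms: none
Why: Jacobsen hydrolytic kinetic resolution, in which the chiral cobalt catalyst hydrolyses the (S)-epoxide selectively so that the unreacted (R)-epoxide is recovered in high enantiomeric purity; this fixes the future C6 stereocentre.

Step 4
Reactants: 5 pyrrolidine; 6 propanoyl chloride
Product: 7 1-(pyrrolidin-1-yl)propan-1-one
Conditions: Et3N, CH2Cl2, 0 °C
Reagents that add atoms: none
Why: Schotten–Baumann-type N-acylation of a secondary amine by an acid chloride.

Step 5
Reactants: 7 1-(pyrrolidin-1-yl)propan-1-one; 4 (2R)-2-(2,2-dimethylbut-3-yn-1-yl)oxirane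
Product: 9 (4S)-4-hydroxy-2,6,6-trimethyl-1-(pyrrolidin-1-yl)oct-7-yn-1-one (both C2 epimers), via lithium amide enolate 8 (not isolated)
Conditions: 7 (2.5 equiv), LDA (2.4 equiv), LiCl, THF, −78→0 °C; then 4, 0→25 °C; aq NH4Cl
Reagents that add atoms: none
Why: SN2 opening of the terminal epoxide at its CH2 carbon by a tertiary-amide lithium enolate (a known reaction of N,N-dialkylamide enolates, helped by LiCl), with one equivalent of enolate spent on the alkyne C–H; the carbinol centre is untouched (the descriptor changes from R to S only through priorities) and the new α-centre forms as both epimers, which step 7 erases.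

Step 6
Reactants: 9 (4S)-4-hydroxy-2,6,6-trimethyl-1-(pyrrolidin-1-yl)oct-7-yn-1-one
Product: 10 (4S)-2,6,6-trimethyl-1-oxo-1-(pyrrolidin-1-yl)oct-7-yn-4-yl benzoate (both C2 epimers)
Conditions: BzCl, pyridine, DMAP (cat.), CH2Cl2, 0→25 °C
Reagents that add atoms: benzoyl chloride, O=C(Cl)c1ccccc1
Why: DMAP-catalysed O-acylation of the secondary alcohol; the benzoate is chosen because an ester oxygen is a much poorer donor towards the keteniminium ion of step 7 than an ether or ketal oxygen.

Step 7
Reactants: 10 (4S)-2,6,6-trimethyl-1-oxo-1-(pyrrolidin-1-yl)oct-7-yn-4-yl benzoate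
Product: 13 (4R,6R)-2,2,6-trimethyl-7-oxobicyclo[4.2.0]oct-1(8)-en-4-yl benzoate, via keteniminium triflate 11 (not isolated), via cyclobuteniminium triflate 12 (not isolated)
Conditions: Tf2O (1.2 equiv), 2,4,6-collidine (1.5 equiv), ClCH2CH2Cl (0.02 M), 0→70 °C; then H2O, 25 °C
Reagents that add atoms: water, O
Why: Proposed new method: O-triflation of the amide and loss of the α-proton to collidine give keteniminium ion 11 (both C2 epimers of 10 converge), whose central carbon C2 is attacked by the terminal alkyne carbon C3 while the developing vinyl cation at C3a is captured by the enamine carbon C7a in an asynchronous [2+2] cycloaddition to cyclobuteniminium salt 12, which water hydrolyses to 13; the closest known reactions are the intermolecular keteniminium–alkyne [2+2] cycloaddition to cyclobutenones and the intramolecular keteniminium–alkene [2+2] cycloaddition to bicyclo[n.2.0]alkanones, and their combination on a tethered alkyne with a quaternary α-carbon is the untested element. The cyclohexane ring closes through the C7a–C3a bond over the four-atom tether C7–C6–C5–C4 in a 6-exo-dig sense (C3 stays outside the ring), and the cyclobutene ring closes in the same event through the C2–C3 bond as the four-membered ring of the cycloaddition. The only new stereocentre, C7a, is controlled by the C6 benzoyloxy stereocentre: the chair-like tether places the benzoate equatorial, away from the axial C4 methyl group, and since the flat four-membered ring forces the C7a methyl group axial, only the face of the keteniminium α-carbon that puts this methyl group trans to the benzoate (7aR) can be reached from that chair. The step needs fused rather than bridged regiochemistry, which is secured by the polarisation of the terminal alkyne (positive charge on the more substituted C3a) and by the tether length, and it needs cyclisation to outrun intermolecular reaction, which the gem-dimethyl group at C4 and high dilution favour. The ester oxygen at C6, γ to the amide carbon, is too weak a donor to add to the keteniminium carbon, and a C7a epimer, should any form, is a diastereomer of 13 and can be removed by chromatography.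

Step 8
Reactants: 13 (4R,6R)-2,2,6-trimethyl-7-oxobicyclo[4.2.0]oct-1(8)-en-4-yl benzoate
Product: 14 (6R,7aR)-4,4,7a-trimethyl-2-oxo-2,4,5,6,7,7a-hexahydro-1-benzofuran-6-yl benzoate
Conditions: mCPBA, NaHCO3, CH2Cl2, 0→25 °C
Reagents that add atoms: mCPBA (3-chloroperoxybenzoic acid), OOC(=O)c1cccc(Cl)c1
Why: Baeyer–Villiger oxidation driven by the strain of the cyclobutenone, in which the quaternary sp3 carbon C7a migrates in preference to the vinyl carbon C3 and with retention, so O1 enters the C2–C7a bond and the C7a configuration passes unchanged into the butenolide.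

Step 9
Reactants: 14 (6R,7aR)-4,4,7a-trimethyl-2-oxo-2,4,5,6,7,7a-hexahydro-1-benzofuran-6-yl benzoate
Product: 15 (6R,7aR)-6-hydroxy-4,4,7a-trimethyl-5,6,7,7a-tetrahydro-1-benzofuran-2(4H)-one (6-epi-loliolide)
Conditions: K2CO3 (cat.), MeOH, 0→25 °C
Reagents that add atoms: none
Why: Zemplén-type base-catalysed transesterification should cleave the secondary benzoate, while the γ,γ-disubstituted butenolide survives because any methanolysis of the lactone would only give a tertiary alkoxide that closes again.

Step 10
Reactants: 15 (6R,7aR)-6-hydroxy-4,4,7a-trimethyl-5,6,7,7a-tetrahydro-1-benzofuran-2(4H)-one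
Product: 16 (7aR)-4,4,7a-trimethyl-7,7a-dihydro-1-benzofuran-2,6(4H,5H)-dione
Conditions: Dess–Martin periodinane, CH2Cl2, 0→25 °C
Reagents that add atoms: none
Why: Dess–Martin oxidation under neutral conditions should give the ketone without base-induced E1cB loss of the lactone oxygen from C7a, which lies β to the new carbonyl group.

Step 11
Reactants: 16 (7aR)-4,4,7a-trimethyl-7,7a-dihydro-1-benzofuran-2,6(4H,5H)-dione
Product: 17 (6S,7aR)-6-hydroxy-4,4,7a-trimethyl-5,6,7,7a-tetrahydro-1-benzofuran-2(4H)-one ((−)-loliolide)
Conditions: L-Selectride (1.1 equiv), THF, −78 °C; aq NH4Cl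
Reagents that add atoms: none
Why: Substrate-controlled hydride reduction in which the axial methyl groups on C4 and C7a block the axial trajectory, so the bulky trialkylborohydride should attack C6 equatorially, from the face of O1, and give the axial (6S)-alcohol cis to the C7a methyl group; at −78 °C the fully β-substituted butenolide should not be reduced.

Step 12
Reactants: 17 (−)-loliolide; 18 hexadecanoyl (palmitoyl) chloride
Product: 19 (6S,7aR)-4,4,7a-trimethyl-2-oxo-2,4,5,6,7,7a-hexahydro-1-benzofuran-6-yl hexadecanoate ((−)-3-O-palmitoylloliolide)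
Conditions: pyridine, DMAP (cat.), CH2Cl2, 0→25 °C
Reagents that add atoms: none
Why: DMAP-catalysed esterification of the axial secondary alcohol with the acid chloride, with retention at C6.

## Compound list

1 | 2,2-dimethylpent-4-enal | C=CCC(C)(C)C=O | starting material
2 | 4,4-dimethylhex-1-en-5-yne | C=CCC(C)(C)C#C | intermediate
3 | rac-2-(2,2-dimethylbut-3-yn-1-yl)oxirane | C#CC(C)(C)CC1CO1 | intermediate
4 | (2R)-2-(2,2-dimethylbut-3-yn-1-yl)oxirane | C#CC(C)(C)C[C@@H]1CO1 | intermediate
5 | pyrrolidine | C1CCNC1 | starting material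
6 | propanoyl chloride | CCC(=O)Cl | starting material
7 | 1-(pyrrolidin-1-yl)propan-1-one | CCC(=O)N1CCCC1 | intermediate
8 | lithium 1-(pyrrolidin-1-yl)prop-1-en-1-olate (not isolated) | [Li+].CC=C([O-])N1CCCC1 | intermediate
9 | (4S)-4-hydroxy-2,6,6-trimethyl-1-(pyrrolidin-1-yl)oct-7-yn-1-one (both C2 epimers) | C#CC(C)(C)C[C@@H](O)CC(C)C(=O)N1CCCC1 | intermediate
10 | (4S)-2,6,6-trimethyl-1-oxo-1-(pyrrolidin-1-yl)oct-7-yn-4-yl benzoate (both C2 epimers) | C#CC(C)(C)C[C@@H](OC(=O)c1ccccc1)CC(C)C(=O)N1CCCC1 | intermediate
11 | 1-[(4R)-4-(benzoyloxy)-2,6,6-trimethyloct-1-en-7-yn-1-ylidene]pyrrolidin-1-ium triflate (not isolated) | C#CC(C)(C)C[C@@H](OC(=O)c1ccccc1)CC(C)=C=[N+]1CCCC1.[O-]S(=O)(=O)C(F)(F)F | intermediate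
12 | 1-[(4R,6R)-4-(benzoyloxy)-2,2,6-trimethylbicyclo[4.2.0]oct-1(8)-en-7-ylidene]pyrrolidin-1-ium triflate (not isolated) | C1CC[N+](C1)=C2C=C3C(C)(C)C[C@@H](OC(=O)c4ccccc4)C[C@@]23C.[O-]S(=O)(=O)C(F)(F)F | intermediate
13 | (4R,6R)-2,2,6-trimethyl-7-oxobicyclo[4.2.0]oct-1(8)-en-4-yl benzoate | O=C1C=C2C(C)(C)C[C@@H](OC(=O)c3ccccc3)C[C@@]12C | intermediate
14 | (6R,7aR)-4,4,7a-trimethyl-2-oxo-2,4,5,6,7,7a-hexahydro-1-benzofuran-6-yl benzoate | O=C(c1ccccc1)O[C@@H]1CC(C)(C)C2=CC(=O)O[C@]2(C)C1 | intermediate
15 | (6R,7aR)-6-hydroxy-4,4,7a-trimethyl-5,6,7,7a-tetrahydro-1-benzofuran-2(4H)-one (6-epi-loliolide) | O[C@@H]1CC(C)(C)C2=CC(=O)O[C@]2(C)C1 | intermediate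
16 | (7aR)-4,4,7a-trimethyl-7,7a-dihydro-1-benzofuran-2,6(4H,5H)-dione | O=C1CC(C)(C)C2=CC(=O)O[C@]2(C)C1 | intermediate
17 | (6S,7aR)-6-hydroxy-4,4,7a-trimethyl-5,6,7,7a-tetrahydro-1-benzofuran-2(4H)-one ((−)-loliolide) | O[C@H]1CC(C)(C)C2=CC(=O)O[C@]2(C)C1 | intermediate
18 | hexadecanoyl (palmitoyl) chloride | CCCCCCCCCCCCCCCC(=O)Cl | starting material
19 | (6S,7aR)-4,4,7a-trimethyl-2-oxo-2,4,5,6,7,7a-hexahydro-1-benzofuran-6-yl hexadecanoate ((−)-3-O-palmitoylloliolide) | CCCCCCCCCCCCCCCC(=O)O[C@H]1CC(C)(C)C2=CC(=O)O[C@]2(C)C1 | target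

Total step count: 12.
Longest linear sequence: 11 steps (steps 1–3 and 5–12, from 1 to 19).

## Steps most likely to fail

Step 7 (proposed new method). The keteniminium ion may be consumed by intermolecular reaction or proton loss before the hindered, tert-alkyl-substituted alkyne is engaged, or the cyclobuteniminium salt or cyclobutenone may open under the conditions. The fallback uses only known reactions, sets out from 10 and returns at 14. Semi-hydrogenation of the alkyne of 10 (H2, Lindlar catalyst, quinoline, EtOAc) would give (4S)-2,6,6-trimethyl-1-oxo-1-(pyrrolidin-1-yl)oct-7-en-4-yl benzoate F1. The established intramolecular keteniminium–alkene [2+2] cycloaddition (Tf2O, collidine, ClCH2CH2Cl, heat; then water) should then give, under the same chair control, the cis-fused cyclobutanone (1S,4R,6R)-2,2,6-trimethyl-7-oxobicyclo[4.2.0]octan-4-yl benzoate F2. Baeyer–Villiger oxidation with mCPBA, the quaternary carbon migrating, gives the saturated lactone (3aS,6R,7aR)-4,4,7a-trimethyl-2-oxooctahydro-1-benzofuran-6-yl benzoate F3. α-Selenenylation (LiHMDS, PhSeBr, THF, −78 °C), which should occur on the lactone face that bears C3a–H, gives (3aS,6R,7aR)-4,4,7a-trimethyl-2-oxo-3-(phenylselanyl)octahydro-1-benzofuran-6-yl benzoate F4. Oxidation with H2O2 and syn-elimination towards C3a–H installs the C3=C3a double bond and gives 14.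

Step 5. Proton transfer from the alkyne C–H may quench the amide enolate faster than it opens the epoxide, and the γ-hydroxy amide may lactonise on work-up with loss of pyrrolidine. The fallback sets out from 4 and returns at 9, and uses a soft nucleophile that cannot deprotonate the alkyne. Diethyl methylmalonate with NaOEt in EtOH opens 4 at its CH2 carbon and the alkoxide lactonises to ethyl (5R)-5-(2,2-dimethylbut-3-yn-1-yl)-3-methyl-2-oxooxolane-3-carboxylate F5 (C3 epimers). Krapcho dealkoxycarbonylation (LiCl, wet DMSO, 150 °C) gives (5S)-5-(2,2-dimethylbut-3-yn-1-yl)-3-methyloxolan-2-one F6 (C3 epimers). Aminolysis of the lactone with pyrrolidine and AlMe3 (CH2Cl2, 40 °C) gives 9.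

Step 11. Hydride may be delivered to the butenolide instead of the ketone, the basic reagent may trigger β-elimination of the C7a–O1 bond through the C7 enolate, or facial selectivity at C6 may be incomplete. The fallback sets out from 15, so that steps 10 and 11 are not needed, and returns at 17. Mitsunobu inversion of the equatorial alcohol 15 with 4-nitrobenzoic acid (PPh3, DIAD, toluene, 0→40 °C; the axial trajectory is hindered, so forcing conditions are expected) gives (6S,7aR)-4,4,7a-trimethyl-2-oxo-2,4,5,6,7,7a-hexahydro-1-benzofuran-6-yl 4-nitrobenzoate F7. Methanolysis (K2CO3, MeOH) gives 17.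

## Further compounds

F1 | step 7 | (4S)-2,6,6-trimethyl-1-oxo-1-(pyrrolidin-1-yl)oct-7-en-4-yl benzoate (both C2 epimers) | C=CC(C)(C)C[C@@H](OC(=O)c1ccccc1)CC(C)C(=O)N1CCCC1
F2 | step 7 | (1S,4R,6R)-2,2,6-trimethyl-7-oxobicyclo[4.2.0]octan-4-yl benzoate | O=C1C[C@H]2C(C)(C)C[C@@H](OC(=O)c3ccccc3)C[C@@]12C
F3 | step 7 | (3aS,6R,7aR)-4,4,7a-trimethyl-2-oxooctahydro-1-benzofuran-6-yl benzoate | O=C(c1ccccc1)O[C@@H]1CC(C)(C)[C@@H]2CC(=O)O[C@]2(C)C1
F4 | step 7 | (3aS,6R,7aR)-4,4,7a-trimethyl-2-oxo-3-(phenylselanyl)octahydro-1-benzofuran-6-yl benzoate (C3 epimers) | O=C(c1ccccc1)O[C@@H]1CC(C)(C)[C@@H]2C([Se]c3ccccc3)C(=O)O[C@]2(C)C1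
F5 | step 5 | ethyl (5R)-5-(2,2-dimethylbut-3-yn-1-yl)-3-methyl-2-oxooxolane-3-carboxylate (C3 epimers) | O=C1O[C@H](CC(C)(C)C#C)CC1(C)C(=O)OCC
F6 | step 5 | (5S)-5-(2,2-dimethylbut-3-yn-1-yl)-3-methyloxolan-2-one (C3 epimers) | O=C1O[C@H](CC(C)(C)C#C)CC1C
F7 | step 11 | (6S,7aR)-4,4,7a-trimethyl-2-oxo-2,4,5,6,7,7a-hexahydro-1-benzofuran-6-yl 4-nitrobenzoate | O=C(c1ccc(cc1)[N+](=O)[O-])O[C@H]1CC(C)(C)C2=CC(=O)O[C@]2(C)C1
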